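**Retrosynthetic overview** (ring numbering: C1 ketone, C2 vinyl CH, C3 enol-ether carbon, C4 ketal carbon, C5 CH2, C6 allyl-bearing CH)
- Feature: the only ring to build is the cyclohexenone C1(=O)–C2H=C3(OMe)–C4(OMe)(OAr)–C5H2–C6H(allyl). Its enol-ether methoxy sits on C3, beside the fully substituted C4. A (MeO)2C=CH–C(OSiMe3)=CH–R diene places exactly this oxygen pattern in a Diels–Alder adduct.
- C4–OMe is traced back to C4–CO2H (decarboxylative methoxylation through a planar aryl oxocarbenium ion, methanol entering anti to the C6 allyl), and the acid to C4–CHO.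
- The formyl cyclohexenone is cut at C5–C6 and C3–C4: an enantioselective [4+2] of the heptatriene diene with 2-(2-allyl-4,5-dimethoxyphenoxy)acrolein. This is the only ring formation; the arene is bought.
- Diene: 1,1-dimethoxyethene plus pent-4-enoyl chloride, then O-silylation. Dienophile: 3,4-dimethoxyphenol by O-allylation, Claisen rearrangement, O-alkylation with bromoacetaldehyde diethyl acetal, hydrolysis and α-methylenation.

Key step: step 8

Assumption: the sense of induction of the salen–cobalt catalyst on this enal is taken by analogy. The (R,R) catalyst is written, and its (S,S) antipode is used instead if the major adduct proves to be (R) at the allyl-bearing carbon.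

**Step 1**
Reactants: 1 1,1-dimethoxyethene; 2 pent-4-enoyl chloride
Product: 3 1,1-dimethoxyhepta-1,6-dien-3-one
Conditions: 1 (2.2 equiv), Et2O, 0 °C to rt; vacuum distillation
Reagents that add atoms: none
Why: C-acylation of a ketene acetal, in which the nucleophilic CH2 of 1 attacks the acid chloride and the acidic proton of the resulting dimethoxycarbenium ion passes to a second equivalent of 1, while leaving out an amine base prevents ketene formation from 2.

**Step 2**
Reactants: 3 1,1-dimethoxyhepta-1,6-dien-3-one
Product: 4 (3Z)-1,1-dimethoxy-3-(trimethylsilyloxy)hepta-1,3,6-triene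
Conditions: TMSOTf, Et3N, Et2O, 0 °C; pentane, filtration, Kugelrohr distillation
Reagents that add atoms: trimethylsilyl trifluoromethanesulfonate, C[Si](C)(C)OS(=O)(=O)C(F)(F)F
Why: Soft enolisation with O-silylation, where the CH2 next to the ketone (future C6) is the only enolisable site and amine/silyl triflate conditions favour the Z silyl enol ether, so the allyl chain lies "outside" in the s-cis diene.

**Step 3**
Reactants: 5 3,4-dimethoxyphenol; 6 allyl bromide
Product: 7 4-(allyloxy)-1,2-dimethoxybenzene
Conditions: K2CO3, acetone, reflux
Reagents that add atoms: none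
Why: Williamson ether synthesis, in which the phenoxide displaces bromide from the allylic halide by SN2 and O-alkylation dominates under carbonate/acetone conditions.

**Step 4**
Reactants: 7 4-(allyloxy)-1,2-dimethoxybenzene
Product: 8 2-allyl-4,5-dimethoxyphenol
Conditions: PhNEt2, 200 °C
Reagents that add atoms: none
Why: Aromatic Claisen rearrangement ([3,3] shift, then tautomerisation), where the ortho position between the two oxygen substituents is crowded, so the allyl group should migrate to the open ortho position and give the substitution pattern of the target's arene.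

**Step 5**
Reactants: 8 2-allyl-4,5-dimethoxyphenol; 9 bromoacetaldehyde diethyl acetal
Product: 10 1-allyl-2-(2,2-diethoxyethoxy)-4,5-dimethoxybenzene
Conditions: K2CO3, NaI (cat.), DMF, 100 °C
Reagents that add atoms: none
Why: Williamson alkylation of the phenoxide with a sluggish β,β-dialkoxy primary bromide, hence DMF, heat and iodide catalysis, while carbonate is too weak a base to move the allyl double bond into conjugation.

**Step 6**
Reactants: 10 1-allyl-2-(2,2-diethoxyethoxy)-4,5-dimethoxybenzene
Product: 11 2-(2-allyl-4,5-dimethoxyphenoxy)acetaldehyde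
Conditions: 1 M HCl, THF, 40 °C; used directly
Reagents that add atoms: water, O
Why: Acid-catalysed acetal hydrolysis, for which dilute aqueous acid suffices, whereas cyclodehydration to a benzofuran needs strong dehydrating acid and could here use only the crowded position between two oxygen substituents.

**Step 7**
Reactants: 11 2-(2-allyl-4,5-dimethoxyphenoxy)acetaldehyde
Product: 12 2-(2-allyl-4,5-dimethoxyphenoxy)acrolein
Conditions: 37% aq. HCHO, pyrrolidine (10 mol %), EtCO2H (10 mol %), i-PrOH, 45 °C; stored cold with BHT
Reagents that add atoms: formaldehyde, C=O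
Why: Amine-catalysed α-methylenation (Mannich condensation via the enamine of 11, then loss of the amine), a standard way from alkoxy- and aryloxyacetaldehydes to 2-oxygenated acroleins, and the product has no α-hydrogen left for a second condensation.

**Step 8**
Reactants: 4 (3Z)-1,1-dimethoxy-3-(trimethylsilyloxy)hepta-1,3,6-triene; 12 2-(2-allyl-4,5-dimethoxyphenoxy)acrolein
Product: 14 (1S,5S)-5-allyl-1-(2-allyl-4,5-dimethoxyphenoxy)-2-methoxy-4-oxocyclohex-2-ene-1-carbaldehyde (CHO cis to allyl), via silyl enol ether ketal cycloadduct 13 (not isolated)
Conditions: [(R,R)-N,N'-bis(3,5-di-tert-butylsalicylidene)cyclohexane-1,2-diamine]Co(III) SbF6 (5 mol %), 4 Å MS, CH2Cl2, −40 °C; then TFA (cat.), CH2Cl2, 0 °C; chromatographic removal of the minor diastereomer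
Reagents that add atoms: none
Why: The cationic cobalt(III) centre binds the formyl oxygen of 12 and lowers the LUMO of the captodative alkene, and the ring forms by a suprafacial but very asynchronous [4+2] in which C6 of 4 (where both methoxy groups and the silyloxy group pile up electron density) bonds first to the unsubstituted methylene C5 and the ketene-acetal carbon C3 then closes on C4, after which catalytic TFA makes 13 lose MeOSiMe3 to leave the C1 ketone and the C2=C3 methoxy enol ether. The closest known reactions are the thermal Diels–Alder additions of 1,1-dialkoxy-3-silyloxybutadienes to 2-substituted acroleins and the salen–metal-catalysed enantioselective Diels–Alder additions of 1-amino-3-silyloxydienes to 2-substituted acroleins, and 2-oxygenated acroleins are established dienophiles. The one new ring, carbocycle C1–C6, is closed by intermolecular cycloaddition (bonds C5–C6 and C3–C4), and if the second bond lags so far that a zwitterion forms, its enolate carbon C4 collapses on the dimethoxycarbenium carbon C3 in a six-membered Michael-type closure to the same skeleton. C4 is set directly by the enal face that the salen ligand leaves open, whereas C6 follows from that face only together with the formyl-endo orientation and the Z geometry of the silyl enol ether, which place CHO and allyl cis. Because endo and exo adducts from one enal face have opposite configuration at C6 and C4 is erased later, the minor diastereomer is removed at the stage of 14 so that it cannot lower the enantiomeric purity of the target. The step needs regioselectivity, secured by the matched polarisation of diene (nucleophilic C6) and enal (electrophilic C5), and chemoselectivity for C=C over C=O, secured by the open CH2 terminus, the mild Lewis acid and the low temperature.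

**Step 9**
Reactants: 14 (1S,5S)-5-allyl-1-(2-allyl-4,5-dimethoxyphenoxy)-2-methoxy-4-oxocyclohex-2-ene-1-carbaldehyde
Product: 15 (1S,5S)-5-allyl-1-(2-allyl-4,5-dimethoxyphenoxy)-2-methoxy-4-oxocyclohex-2-ene-1-carboxylic acid
Conditions: NaClO2, NaH2PO4, 2-methyl-2-butene (large excess), t-BuOH/H2O, 0 °C; cold extraction at pH 4, used without heating
Reagents that add atoms: sodium chlorite, [Na+].[O-]Cl=O
Why: Pinnick oxidation, in which chlorous acid adds to the non-enolisable formyl group and fragments to the acid at pH about 4 without touching the terminal alkenes or either stereocentre, and the excess alkene removes hypochlorous acid before it can chlorinate the trialkoxyarene or C2.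

**Step 10**
Reactants: 15 (1S,5S)-5-allyl-1-(2-allyl-4,5-dimethoxyphenoxy)-2-methoxy-4-oxocyclohex-2-ene-1-carboxylic acid
Product: 17 (4R,6S)-6-allyl-4-(2-allyl-4,5-dimethoxyphenoxy)-3,4-dimethoxycyclohex-2-en-1-one (target), via C4 aryloxocarbenium ion 16 (not isolated)
Conditions: graphite anode, Pt cathode, undivided cell, NaOMe (0.2 equiv), MeOH, 0 °C, constant current, 2.2 F/mol; then pH 7 buffer; Et3N-deactivated silica
Reagents that add atoms: methanol, CO
Why: Hofer–Moest (non-Kolbe) anodic decarboxylation, known to turn α-alkoxy and α-aryloxy acids into mixed acetals in methanol: two-electron oxidation on carbon (first electron from the trialkoxyaryl ether/carboxylate pair, then loss of CO2 and oxidation of the captodative C4 radical) gives planar ion 16, whose half-chair holds the C6 allyl pseudo-equatorial, so methanol adds along the pseudo-axial line on the face opposite the allyl group, as nucleophiles do with 5-substituted cyclohexenones, and this sets (4R) from the untouched (6S) centre.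

**Compound list**
1 | 1,1-dimethoxyethene | C=C(OC)OC | starting material
2 | pent-4-enoyl chloride | C=CCCC(=O)Cl | starting material
3 | 1,1-dimethoxyhepta-1,6-dien-3-one | C=CCCC(=O)C=C(OC)OC | intermediate
4 | (3Z)-1,1-dimethoxy-3-(trimethylsilyloxy)hepta-1,3,6-triene | C=CC/C=C(\O[Si](C)(C)C)C=C(OC)OC | intermediate
5 | 3,4-dimethoxyphenol | COc1ccc(O)cc1OC | starting material
6 | allyl bromide | C=CCBr | starting material
7 | 4-(allyloxy)-1,2-dimethoxybenzene | C=CCOc1ccc(OC)c(OC)c1 | intermediate
8 | 2-allyl-4,5-dimethoxyphenol | C=CCc1cc(OC)c(OC)cc1O | intermediate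
9 | bromoacetaldehyde diethyl acetal | CCOC(CBr)OCC | starting material
10 | 1-allyl-2-(2,2-diethoxyethoxy)-4,5-dimethoxybenzene | C=CCc1cc(OC)c(OC)cc1OCC(OCC)OCC | intermediate
11 | 2-(2-allyl-4,5-dimethoxyphenoxy)acetaldehyde | C=CCc1cc(OC)c(OC)cc1OCC=O | intermediate
12 | 2-(2-allyl-4,5-dimethoxyphenoxy)acrolein | C=C(C=O)Oc1cc(OC)c(OC)cc1CC=C | intermediate
13 | (1R,5S)-5-allyl-1-(2-allyl-4,5-dimethoxyphenoxy)-2,2-dimethoxy-4-(trimethylsilyloxy)cyclohex-3-ene-1-carbaldehyde | C=CCc1cc(OC)c(OC)cc1O[C@@]1(C=O)C[C@H](CC=C)C(O[Si](C)(C)C)=CC1(OC)OC | intermediate
14 | (1S,5S)-5-allyl-1-(2-allyl-4,5-dimethoxyphenoxy)-2-methoxy-4-oxocyclohex-2-ene-1-carbaldehyde | C=CCc1cc(OC)c(OC)cc1O[C@@]1(C=O)C[C@H](CC=C)C(=O)C=C1OC | intermediate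
15 | (1S,5S)-5-allyl-1-(2-allyl-4,5-dimethoxyphenoxy)-2-methoxy-4-oxocyclohex-2-ene-1-carboxylic acid | C=CCc1cc(OC)c(OC)cc1O[C@@]1(C(=O)O)C[C@H](CC=C)C(=O)C=C1OC | intermediate
16 | (S)-(5-allyl-2-methoxy-4-oxocyclohex-2-en-1-ylidene)(2-allyl-4,5-dimethoxyphenyl)oxonium | C=CCc1cc(OC)c(OC)cc1[O+]=C1C[C@H](CC=C)C(=O)C=C1OC | intermediate
17 | (4R,6S)-6-allyl-4-(2-allyl-4,5-dimethoxyphenoxy)-3,4-dimethoxycyclohex-2-en-1-one | C=CCc1cc(OC)c(OC)cc1O[C@]1(OC)C[C@H](CC=C)C(=O)C=C1OC | target

**Totals**
Total step count: 10. Longest linear sequence: 8 (steps 3 to 10).

**Steps most likely to fail**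

1. Step 8.
   - Once the aldehyde is bound to a Lewis acid, the diene may attack the formyl carbon (hetero-Diels–Alder or aldol pathway) instead of the C=C bond.
   - The reaction may stop after the first bond as an open-chain Michael adduct.
   - Endo/exo or facial control may be weak.
   - Trace acid may protonate the ketene acetal.
   - Fallback (sets out from 4 and 12, returns at 14): the two partners are combined without any catalyst in toluene at room temperature to 60 °C. This is the mode in which dienes of this class are known to add to the C=C bond of enals. It gives the racemic silyl enol ether ketal cycloadduct F1. Catalytic TFA converts it into the racemic formyl cyclohexenone F2, and the cis (endo) diastereomer is isolated on silica. Its enantiomers are separated by preparative chromatography on a chiral stationary phase, and the (1S,5S) enantiomer is 14.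

2. Step 10.
   - The trialkoxyarene of substrate or product may be oxidised beyond the wanted two electrons (ring methoxylation, methoxylation at the benzylic allyl CH2, or mesolytic loss of the aryloxy group).
   - The ion may lose a proton from C5 and aromatise.
   - Acid built up at the anode may exchange the aryloxy group for methoxy.
   - Facial selectivity of the capture may be modest.
   - Fallback (sets out from 15, returns at 17 through ion 16): 15 is coupled with N-hydroxyphthalimide (DIC, cat. DMAP, CH2Cl2, 0 °C) to the redox-active N-hydroxyphthalimide ester F3. This is irradiated with blue light in MeCN/MeOH with a phenothiazine organophotocatalyst and LiBF4, which reduces the ester and releases the C4 radical. The catalyst radical cation is too weak an oxidant to touch the arene, but it oxidises that radical to 16, which methanol captures. This is the known decarboxylative radical–polar crossover etherification.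

3. Step 9.
   - Hypochlorous acid may chlorinate the electron-rich arene or C2 of the vinylogous ester before the scavenger intercepts it.
   - The vinylogous β-keto acid may lose CO2 with protonation during work-up.
   - Fallback (sets out from 14, returns at 17 through ion 16, by-passing 15): Baeyer–Villiger oxidation (mCPBA, Na2HPO4, CH2Cl2, 0 °C) lets the tertiary, oxygen-bearing C4 migrate with retention to the C4 formate F4. Any competing hydride migration merely gives 15. As an α-acyloxy ether, F4 is ionised with catalytic TMSOTf in the presence of MeOSiMe3 in CH2Cl2 at −78 °C, and the methoxy group is delivered to 16 with the same facial bias as in step 10.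

**Further compounds**
F1 | step 8 | racemic 5-allyl-1-(2-allyl-4,5-dimethoxyphenoxy)-2,2-dimethoxy-4-(trimethylsilyloxy)cyclohex-3-ene-1-carbaldehyde (CHO cis to allyl, both enantiomers) | C=CCc1cc(OC)c(OC)cc1O[C@@]1(C=O)C[C@H](CC=C)C(O[Si](C)(C)C)=CC1(OC)OC.C=CCc1cc(OC)c(OC)cc1O[C@]1(C=O)C[C@@H](CC=C)C(O[Si](C)(C)C)=CC1(OC)OC
F2 | step 8 | racemic 5-allyl-1-(2-allyl-4,5-dimethoxyphenoxy)-2-methoxy-4-oxocyclohex-2-ene-1-carbaldehyde (CHO cis to allyl, both enantiomers) | C=CCc1cc(OC)c(OC)cc1O[C@@]1(C=O)C[C@H](CC=C)C(=O)C=C1OC.C=CCc1cc(OC)c(OC)cc1O[C@]1(C=O)C[C@@H](CC=C)C(=O)C=C1OC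
F3 | step 10 | 1,3-dioxoisoindolin-2-yl (1S,5S)-5-allyl-1-(2-allyl-4,5-dimethoxyphenoxy)-2-methoxy-4-oxocyclohex-2-ene-1-carboxylate | C=CCc1cc(OC)c(OC)cc1O[C@@]1(C(=O)ON2C(=O)c3ccccc3C2=O)C[C@H](CC=C)C(=O)C=C1OC
F4 | step 9 | (1R,5S)-5-allyl-1-(2-allyl-4,5-dimethoxyphenoxy)-2-methoxy-4-oxocyclohex-2-en-1-yl formate | C=CCc1cc(OC)c(OC)cc1O[C@@]1(OC=O)C[C@H](CC=C)C(=O)C=C1OC
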